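The ratio of two late electrophile readings tells us what to do with the next run: charge more free base, or leave it and wait.

| flask | electrophile | nucleophile | free base | protic impurity | remark | time |
|---|---|---|---|---|---|---|
| Wednesday's | 1 M | 1.2 M | 0.81 M | 0.50 M | run made earlier |  |
| Saturday's | 1 M | 1.2 M | 1.2 M | 0.50 M | run made earlier |  |
| green | 1.0 M | 1.20 M | 1.00 M | 0.500 M |  | 4.0 d |
| blue | 1.0 M | 1.20 M | 1.50 M | 0.500 M |  | 4.0 d |

| run | time / d | electrophile / % | target / % |
|---|---|---|---|
| Wednesday's | 0.333 | 37 | 46 |
| Wednesday's | 1.04 | 16 | 48 |
| Wednesday's | 1.67 | 10 | 49 |
| Wednesday's | 3.00 | 2 | 46 |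
| Saturday's | 0.333 | 41 | 42 |
| Saturday's | 1.04 | 19 | 49 |
| Saturday's | 1.67 | 10 | 47 |
| Saturday's | 3.00 | 4 | 47 |

(each reading ± 2 percentage points)

- part of the electrophile that has reacted at the end, green
- part of the electrophile that has reacted at the end, blue
- what raising the concentration of free base from its lowest to its highest value here does to the part of the electrophile that has reacted (changes below 5 percentage points count as none) (it falls / no change / it rises)

- the earlier runs were read with a standard deviation of 2 percentage points

Let a be the fraction of the charged electrophile still there. Wednesday's and Saturday's runs, with free base at 0.81 M and 1.2 M, differ in a by no more than 4 points, against a scatter of 2.8 points on such a difference, so we average them at each time: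

a = 17.5% at 1.04 d, 10.0% at 1.67 d, 3.00% at 3.00 d

logarithm of the ratio over the time, first stretch: 0.888 d⁻¹

the same, second stretch: 0.905 d⁻¹

The two stretches read alike, so this tail looks pseudo-first-order: the rate goes with a itself. Over the whole stretch we get 0.900 d⁻¹, and we call this λ, the tail constant: the logarithm of the ratio of two late values of a, divided by the time between them. Carried on to the end:

a at 4.0 d = 3.00% × exp(−λ × 1.00 d) = 1.22%, so 98.8% has reacted

The mean 3.00% carries a scatter of 1.4 points, about half of itself, and the leftover inherits that. It still lies below the margin, so we keep free base at green's 1.00 M, run blue's 1.50 M as a check, and stop at 4.0 d.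

The forecast gives 98% for green (95% to 100%), 98% for blue (93% to 100%) and no change, holding that “the base has little kinetic effect here”, slightly below our figure.

The flasks give 98.3% for green and 98.4% for blue: no change, a change of 0.1 points.

    electrophile + target → side product (k = 0.0300 L mol⁻¹ h⁻¹)
    nucleophile + acid set free ⇌ protonated nucleophile, settled at all times (K = 1200 L mol⁻¹)
    electrophile + protic impurity → quenched substrate (k = 0.0400 L mol⁻¹ h⁻¹)
    electrophile + nucleophile → acid set free + target (k = 0.170 L mol⁻¹ h⁻¹)
    acid set free + free base ⇌ salt of the base (K = 2.60 L mol⁻¹, k = 2.10 L mol⁻¹ h⁻¹)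

In blue, electrophile used in making target over that lost to quenched substrate stands at 5.4 after 0.111 d and at 0.49 after 4.00 d, when free nucleophile is 2.8% of its charge. Carried by λ, blue's 17% at 25 h becomes 1.16% at 4.0 d, where blue holds 1.6%. Blue's answer has moved by 5 points with nucleophile down at 0.815 M.

The numbers in the tables come from a simulation on assumed constants; noise was put on by code.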